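**Retrosynthetic overview**

1. Target ⇒ phenol desilylation, reduction of a C2 ketone by hydride delivered from the C4 β-hydroxyl, and acylation of the C6 α-hydroxyl ⇒ 4β,6α-dihydroxydauc-8-en-2-one plus silyl-protected 4-hydroxybenzoic acid.
2. Seven-membered ring (formed second): ring-closing metathesis at C8=C9 between an allyl group on C1 and a methallyl carbinol at C6; C6–C7 comes from chelation-controlled methallylation of a C5 aldehyde.
3. C5–C6 and C1–C10: a CH2 unit tethered through silicon to the C4 oxygen cyclises as a radical onto C5 of a cyclopentenone (necessarily cis to O4), and the resulting C1 radical is allylated anti to it.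
4. Five-membered ring (formed first): it carries oxygen at C2 and at the tertiary, isopropyl-bearing C4 in a 1,3-relation, with the methyl-bearing C1 between C2 and the fusion carbon C5. This is the pattern of a 4-hydroxy-4-alkyl-2-methylcyclopent-2-enone, which a 2,3,5-trisubstituted furylmethanol gives by Piancatelli rearrangement (C3–C4 formed).
5. The furan comes from methyl 3-methylfuran-2-carboxylate by Friedel–Crafts isopropylation at C5 and ester reduction.

Key step: step 3

Convention: daucane numbering is used for all intermediates (C1 methyl-bearing quaternary carbon, C2 carbinol/ketone, C3 methylene, C4 isopropyl carbinol, C5 fusion CH, C6 ester carbon, C8=C9 alkene). β is the face of the five-membered ring that carries the C1 methyl; absolute configurations are those of the SMILES strings.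

Assumption: which antipode of the chiral acid in step 3 leads to the (R)-enone cannot be foreseen; the route assumes that screening of both antipodes identifies it.

**Route**

Step 1
Reactants: 1 methyl 3-methylfuran-2-carboxylate; 2 2-chloropropane
Product: 3 methyl 5-isopropyl-3-methylfuran-2-carboxylate
Conditions: AlCl3, CH2Cl2, 0 °C to rt
Reagents that add atoms: none
Why: Friedel–Crafts alkylation places the isopropyl cation at C5, the only free α-position and the site at which 2-furoates undergo electrophilic substitution, while the ester tempers the ring against acid-induced polymerisation.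

Step 2
Reactants: 3 methyl 5-isopropyl-3-methylfuran-2-carboxylate
Product: 4 (5-isopropyl-3-methylfuran-2-yl)methanol
Conditions: LiAlH4, Et2O, 0 °C
Reagents that add atoms: none
Why: Hydride reduction of the ester to the primary alcohol leaves the furan untouched; the acid-sensitive carbinol should be used without storage.

Step 3
Reactants: 4 (5-isopropyl-3-methylfuran-2-yl)methanol
Product: 5 (R)-4-hydroxy-4-isopropyl-2-methylcyclopent-2-en-1-one
Conditions: one antipode of 3,3'-bis(2,4,6-triisopropylphenyl)-1,1'-binaphthyl-2,2'-diyl N-(trifluoromethylsulfonyl)phosphoramide (10 mol%), PhMe/H2O (biphasic, vigorous stirring), 40 °C, slow addition of 4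
Reagents that add atoms: water, O
Why: Proposed new method: the strong chiral acid ionises the primary carbinol, which the 3-methyl and 5-isopropyl groups make feasible by stabilising the furfuryl cation; water adds at the isopropyl-bearing furan carbon, the hemiketal opens to a 1,4-dihydroxypentadienyl cation, and conrotatory 4π electrocyclisation joins the former carbinol carbon to the isopropyl-bearing carbon (C3–C4), after which proton loss from the oxyallyl cation gives the enone. The closest known reactions are the acid-mediated (racemic) Piancatelli rearrangement of 5-alkyl-2-furylcarbinols, the chiral phosphoric acid-catalysed aza-Piancatelli rearrangement and the chiral N-triflylphosphoramide-catalysed Nazarov cyclisation, in which a chiral phosphate-type counter-ion steers the same kind of closure. The five-membered ring is closed by this 4π conrotatory electrocyclisation of a pentadienyl cation. The only new stereocentre, C4, is set by the sense of conrotation, which the hydrogen-bonded chiral anion must dictate because the CH2 terminus carries no stereochemical information. The step needs productive attack of water at the ring carbon (attack at the exocyclic carbon only returns 4) and no oligomerisation; both furan α-positions are substituted, which blocks the usual furfuryl alcohol polymerisation, and slow addition keeps the concentration of 4 low.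

Step 4
Reactants: 5 (R)-4-hydroxy-4-isopropyl-2-methylcyclopent-2-en-1-one; 6 (bromomethyl)chlorodimethylsilane
Product: 7 (R)-4-{[(bromomethyl)dimethylsilyl]oxy}-4-isopropyl-2-methylcyclopent-2-en-1-one
Conditions: Et3N, 4-(dimethylamino)pyridine (10 mol%), CH2Cl2, 0 °C to rt
Reagents that add atoms: none
Why: Silylation of the tertiary alcohol with a small chlorosilane under nucleophilic catalysis installs the one-carbon radical tether on the C4 oxygen without touching the stereocentre.

Step 5
Reactants: 7 (R)-4-{[(bromomethyl)dimethylsilyl]oxy}-4-isopropyl-2-methylcyclopent-2-en-1-one; 8 allyltributylstannane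
Product: 9 cis-fused 3,3,6-trimethyl-1-isopropyl-6-allyl-2-oxa-3-silabicyclo[3.3.0]octan-7-one (daucane terms: O4 and C6 on the β face bridged by SiMe2, C1 with β-methyl and α-allyl, C2 ketone, 4α-isopropyl)
Conditions: allylSnBu3 (4 equiv), 2,2'-azobis(2-methylpropionitrile) (AIBN, 0.2 equiv in portions), PhH, 80 °C
Reagents that add atoms: none
Why: In this silicon-tethered radical cyclisation with Keck allylation, Bu3Sn• abstracts bromine, the nucleophilic α-silyl radical closes 5-exo-trig onto the enone β-carbon C5 necessarily cis to the C4 oxygen (sets C5), and the tertiary α-keto radical at C1 is trapped by the allylstannane on the convex face anti to the new C5 substituent (sets C1, allyl α and methyl β), releasing Bu3Sn• to carry the chain.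

Step 6
Reactants: 9 cis-fused siloxane ketone
Product: 10 (2R,3S,4R)-4-hydroxy-3-(hydroxymethyl)-2-methyl-4-(propan-2-yl)-2-(prop-2-en-1-yl)cyclopentan-1-one
Conditions: 30% aq. H2O2, KF, KHCO3, THF/MeOH (1:1), rt
Reagents that add atoms: hydrogen peroxide, OO
Why: Tamao oxidation of the fluoride-activated alkoxysilane moves C6 from silicon to oxygen and hydrolysis of the Si–O bonds frees the 1,3-diol, while the hindered ketone and the terminal alkene do not react with buffered peroxide.

Step 7
Reactants: 10 diol ketone
Product: 11 (1R,2R,5R)-5-hydroxy-2-methyl-3-oxo-5-(propan-2-yl)-2-(prop-2-en-1-yl)cyclopentane-1-carbaldehyde (C5 β-formyl, 4β-hydroxyl, 4α-isopropyl, C1 β-methyl and α-allyl)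
Conditions: 2,2,6,6-tetramethylpiperidin-1-oxyl (TEMPO, 10 mol%), PhI(OAc)2, CH2Cl2, rt
Reagents that add atoms: none
Why: The oxoammonium oxidation acts on the primary alcohol, the only oxidisable hydroxyl, and its non-basic medium avoids retro-aldol cleavage and epimerisation at C5.

Step 8
Reactants: 11 keto aldehyde; 12 3-bromo-2-methylprop-1-ene
Product: 13 (2R,3S,4R)-4-hydroxy-3-[(1S)-1-hydroxy-3-methylbut-3-en-1-yl]-2-methyl-4-(propan-2-yl)-2-(prop-2-en-1-yl)cyclopentan-1-one (6α-hydroxyl in daucane terms)
Conditions: In powder, THF/H2O (1:1), rt
Reagents that add atoms: none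
Why: In this aqueous Barbier allylation, which is aldehyde-selective and tolerates free hydroxyls, the C4 β-hydroxyl and the aldehyde oxygen chelate trivalent indium in a six-membered ring cis-fused to the cyclopentane, so the carbonyl oxygen is held toward O4 and the methallyl group enters anti to the quaternary C1 (from the side of H5), which gives the C6 configuration of the target.

Step 9
Reactants: 13 diene diol
Product: 14 4β,6α-dihydroxydauc-8-en-2-one (trans-fused, C1 methyl β, H5 α)
Conditions: second-generation Grubbs catalyst (H2IMes)(PCy3)Cl2Ru=CHPh (5 mol%), CH2Cl2 (0.005 M), 40 °C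
Reagents that add atoms: none
Why: Ring-closing metathesis initiates at the monosubstituted allyl group and closes onto the 1,1-disubstituted methallyl alkene with loss of ethylene, giving the trisubstituted C8=C9 bond of the seven-membered ring with the trans ring fusion already fixed at C1 and C5.

Step 10
Reactants: 15 4-hydroxybenzoic acid
Product: 17 4-[(tert-butyldimethylsilyl)oxy]benzoic acid, via bis-silylated ester 16 (not isolated)
Conditions: TBSCl (2.3 equiv), imidazole, DMF, rt; then AcOH/THF/H2O, rt
Reagents that add atoms: tert-butyldimethylsilyl chloride, CC(C)(C)[Si](C)(C)Cl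
Why: Both hydroxyls are silylated, and the silyl ester, far more labile than the aryl silyl ether, is then hydrolysed selectively by mild aqueous acid.

Step 11
Reactants: 14 4β,6α-dihydroxydauc-8-en-2-one; 17 4-[(tert-butyldimethylsilyl)oxy]benzoic acid
Product: 18 6α-{4-[(tert-butyldimethylsilyl)oxy]benzoyloxy}-4β-hydroxydauc-8-en-2-one
Conditions: DCC, 4-(dimethylamino)pyridine (20 mol%), CH2Cl2, rt
Reagents that add atoms: none
Why: Steglich esterification acylates the secondary C6 hydroxyl with retention (no C–O bond is broken), and the tertiary C4 hydroxyl is inert to the acylpyridinium.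

Step 12
Reactants: 18 keto ester
Product: 19 6α-{4-[(tert-butyldimethylsilyl)oxy]benzoyloxy}dauc-8-ene-2α,4β-diol
Conditions: Me4NBH(OAc)3, MeCN/AcOH (1:1), −20 °C to rt
Reagents that add atoms: none
Why: In this Saksena–Evans hydroxyl-directed reduction the borohydride exchanges an acetate for the C4 β-hydroxyl and delivers hydride intramolecularly to the β face of the C2 ketone, giving the 2α-alcohol (anti-1,3-diol), and the reagent leaves the ester and the alkene alone.

Step 13
Reactants: 19 silyl-protected diol ester
Product: 20 2α,4β-dihydroxy-6α-(4-hydroxybenzoyloxy)dauc-8-ene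
Conditions: Bu4NF, AcOH (1:1), THF, 0 °C
Reagents that add atoms: none
Why: Fluoride cleaves the aryl silyl ether rapidly, and the acetic acid buffer prevents phenoxide-induced acyl migration or ester cleavage.

**Compound list**

1 | methyl 3-methylfuran-2-carboxylate | COC(=O)c1occc1C | starting material
2 | 2-chloropropane | CC(C)Cl | starting material
3 | methyl 5-isopropyl-3-methylfuran-2-carboxylate | COC(=O)c1oc(C(C)C)cc1C | intermediate
4 | (5-isopropyl-3-methylfuran-2-yl)methanol | CC(C)c1cc(C)c(CO)o1 | intermediate
5 | (R)-4-hydroxy-4-isopropyl-2-methylcyclopent-2-en-1-one | CC1=C[C@](O)(C(C)C)CC1=O | intermediate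
6 | (bromomethyl)chlorodimethylsilane | C[Si](C)(Cl)CBr | starting material
7 | (R)-4-{[(bromomethyl)dimethylsilyl]oxy}-4-isopropyl-2-methylcyclopent-2-en-1-one | CC1=C[C@](O[Si](C)(C)CBr)(C(C)C)CC1=O | intermediate
8 | allyltributylstannane | C=CC[Sn](CCCC)(CCCC)CCCC | starting material
9 | cis-fused 3,3,6-trimethyl-1-isopropyl-6-allyl-2-oxa-3-silabicyclo[3.3.0]octan-7-one (allyl anti to the siloxane ring) | C=CC[C@]2(C)[C@@H](C[Si](C)(C)O3)[C@]3(C(C)C)CC2=O | intermediate
10 | (2R,3S,4R)-4-hydroxy-3-(hydroxymethyl)-2-methyl-4-(propan-2-yl)-2-(prop-2-en-1-yl)cyclopentan-1-one | C=CC[C@]1(C)[C@@H](CO)[C@](O)(C(C)C)CC1=O | intermediate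
11 | (1R,2R,5R)-5-hydroxy-2-methyl-3-oxo-5-(propan-2-yl)-2-(prop-2-en-1-yl)cyclopentane-1-carbaldehyde | C=CC[C@]1(C)[C@@H](C=O)[C@](O)(C(C)C)CC1=O | intermediate
12 | 3-bromo-2-methylprop-1-ene | CC(=C)CBr | starting material
13 | (2R,3S,4R)-4-hydroxy-3-[(1S)-1-hydroxy-3-methylbut-3-en-1-yl]-2-methyl-4-(propan-2-yl)-2-(prop-2-en-1-yl)cyclopentan-1-one | C=CC[C@]1(C)[C@@H]([C@@H](O)CC(C)=C)[C@](O)(C(C)C)CC1=O | intermediate
14 | 4β,6α-dihydroxydauc-8-en-2-one | CC1=CC[C@]2(C)[C@@H]([C@@H](O)C1)[C@](O)(C(C)C)CC2=O | intermediate
15 | 4-hydroxybenzoic acid | O=C(O)c1ccc(O)cc1 | starting material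
16 | tert-butyldimethylsilyl 4-[(tert-butyldimethylsilyl)oxy]benzoate | CC(C)(C)[Si](C)(C)OC(=O)c1ccc(O[Si](C)(C)C(C)(C)C)cc1 | intermediate
17 | 4-[(tert-butyldimethylsilyl)oxy]benzoic acid | CC(C)(C)[Si](C)(C)Oc1ccc(C(=O)O)cc1 | intermediate
18 | 6α-{4-[(tert-butyldimethylsilyl)oxy]benzoyloxy}-4β-hydroxydauc-8-en-2-one | CC1=CC[C@]2(C)[C@@H]([C@@H](OC(=O)c3ccc(O[Si](C)(C)C(C)(C)C)cc3)C1)[C@](O)(C(C)C)CC2=O | intermediate
19 | 6α-{4-[(tert-butyldimethylsilyl)oxy]benzoyloxy}dauc-8-ene-2α,4β-diol | CC1=CC[C@]2(C)[C@@H]([C@@H](OC(=O)c3ccc(O[Si](C)(C)C(C)(C)C)cc3)C1)[C@](O)(C(C)C)C[C@@H]2O | intermediate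
20 | 2α,4β-dihydroxy-6α-(4-hydroxybenzoyloxy)dauc-8-ene | CC1=CC[C@]2(C)[C@@H]([C@@H](OC(=O)c3ccc(O)cc3)C1)[C@](O)(C(C)C)C[C@@H]2O | target

**Step count**

Total steps: 13. Longest linear sequence: 12 (steps 1–9 and 11–13); step 10 is a one-step side branch.

**Steps most likely to fail**

1. Step 3 (proposed new method). What may go wrong:
   - the primary carbinol may ionise too slowly at temperatures where the ion pair is tight enough for control;
   - the chiral anion may not steer the sense of conrotation;
   - the ring-opened dienol may tautomerise to the (Z)-enedione, or the cation may lose a proton from the C3 methyl, before closure.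

   Fallback: starting from 4, the rearrangement is run without chiral control under the classical aqueous Lewis acid conditions for 5-alkyl-2-furylcarbinols (ZnCl2, dioxane/H2O, reflux) to give the racemic enone F1. The enantiomers are separated by preparative chromatography on a chiral stationary phase (cellulose tris(3,5-dimethylphenylcarbamate)). The (R)-enantiomer is compound 5, at which the route is rejoined, and the (S)-enantiomer F2 is set aside.

2. Step 5. What may go wrong:
   - slow allyl transfer to the hindered tertiary α-keto radical may give a short radical chain and incomplete conversion;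
   - the 1,3-related isopropyl group may erode facial selectivity at C1.

   Fallback: starting from 7, the cyclisation is run reductively (Bu3SnH, AIBN, PhH, 80 °C, slow addition) to the bicyclic siloxane ketone F3 carrying hydrogen at C1. Soft enolisation under equilibrating conditions (Me3SiCl, NaI, Et3N, MeCN) gives the more substituted C1=C2 trimethylsilyl enol ether F4. Palladium-catalysed Tsuji allylation of this enol ether (allyl methyl carbonate, Pd2(dba)3, 1,2-bis(diphenylphosphino)ethane, THF, reflux) introduces the allyl group at C1 anti to the C5 substituent and returns to compound 9.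

3. Step 8. What may go wrong:
   - if water competes with the tertiary hydroxyl for indium and the chelate does not form, the aldehyde reacts through a conformer with its oxygen turned toward C1, and facial selectivity at C6 is poor or reversed.

   Fallback: starting from 11, the face of the aldehyde is fixed by the reagent instead of the chelate. Brown allylboration with B-(2-methylallyl)diisopinocampheylborane (from the suitable antipode of B-methoxydiisopinocampheylborane and 2-methylallylmagnesium chloride; Et2O, −78 °C, then NaBO3 work-up) gives compound 13 directly; no further compound arises (F0).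

Further compounds
F1 | step 3 | racemic 4-hydroxy-4-isopropyl-2-methylcyclopent-2-en-1-one | CC1=CC(O)(C(C)C)CC1=O
F2 | step 3 | (S)-4-hydroxy-4-isopropyl-2-methylcyclopent-2-en-1-one | CC1=C[C@@](O)(C(C)C)CC1=O
F3 | step 5 | cis-fused 3,3,6-trimethyl-1-isopropyl-2-oxa-3-silabicyclo[3.3.0]octan-7-one (hydrogen at C1, either epimer) | CC2[C@@H](C[Si](C)(C)O3)[C@]3(C(C)C)CC2=O
F4 | step 5 | trimethylsilyl enol ether of F3 (C1=C2) | CC1=C(O[Si](C)(C)C)C[C@]2(C(C)C)O[Si](C)(C)C[C@H]12
F0 | step 8 | none | none
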